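**Retrosynthetic overview**

1. C3 is the only stereocentre and is an enolisable α-aryl ketone carbon, so it is set last: the target comes from catalytic enantioselective protonation of the achiral silyl enol ether of the racemic ketone.
2. The racemic ketone comes from BCl3 unmasking (5-OMe, 4'-O-isopropyl) of a 5,7-dimethoxyisoflavanone.
3. Ring C comes from a one-step isomerisation of a 3,5-dimethoxyphenyl 2-arylacrylate: Fries acyl shift (C4–C4a), then oxa-Michael closure (O1–C2). The enabling feature is that ring A is a phloroglucinol ring (oxygen at C5, C7, C8a), so C4a is ortho/para to three oxygens and, in symmetrical 3,5-dimethoxyphenol, both ortho carbons are equivalent; C2–C3–C4 is an α-aryl acrylate with two electrophilic sites (acyl carbon, CH2 terminus).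
4. The acrylic acid comes from hydroxycarbonylation of an aryl alkyne, the alkyne from the aldehyde, and the 1,1-dimethylallyl group from an aromatic Claisen rearrangement of the prenyl ether of 4-hydroxy-2-methoxybenzaldehyde.
5. Ring order: rings A and B are bought as benzenoid starting materials; ring C is the only ring formed (step 7).

Key step: step 7

Remark on the chemistry: compounds 10 and 11 are carried as racemates (drawn without stereodescriptor) because C3 would not stay defined through Lewis acid or base; its configuration is fixed only in step 10.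

**Route**

Step 1
Reactants: 1 4-hydroxy-2-methoxybenzaldehyde
Product: 2 2-methoxy-4-[(3-methylbut-2-en-1-yl)oxy]benzaldehyde
Conditions: prenyl bromide, K2CO3, acetone, reflux
Reagents that add atoms: 1-bromo-3-methylbut-2-ene, CC(C)=CCBr
Why: Williamson etherification; the phenoxide of 1 should be alkylated at oxygen by the primary allylic bromide (SN2).

Step 2
Reactants: 2 2-methoxy-4-[(3-methylbut-2-en-1-yl)oxy]benzaldehyde
Product: 3 4-hydroxy-2-methoxy-5-(2-methylbut-3-en-2-yl)benzaldehyde
Conditions: N,N-diethylaniline, 195 °C, sealed tube, argon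
Reagents that add atoms: none
Why: Aromatic Claisen rearrangement; the [3,3] shift should bring the dimethyl-substituted terminus of the prenyl group to the ring carbon ortho to oxygen, with C5 preferred because C3 is flanked by two oxygen substituents.

Step 3
Reactants: 3 4-hydroxy-2-methoxy-5-(2-methylbut-3-en-2-yl)benzaldehyde
Product: 4 2-methoxy-5-(2-methylbut-3-en-2-yl)-4-(propan-2-yloxy)benzaldehyde
Conditions: 2-iodopropane, Cs2CO3, DMF, 60 °C
Reagents that add atoms: 2-iodopropane, CC(C)I
Why: Williamson etherification masks the phenol as an isopropyl ether, which is inert to base and mild acid and is cleavable by BCl3 in step 8.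

Step 4
Reactants: 4 2-methoxy-5-(2-methylbut-3-en-2-yl)-4-(propan-2-yloxy)benzaldehyde
Product: 5 1-ethynyl-2-methoxy-5-(2-methylbut-3-en-2-yl)-4-(propan-2-yloxy)benzene
Conditions: dimethyl (1-diazo-2-oxopropyl)phosphonate, K2CO3, MeOH, 0 °C → rt
Reagents that add atoms: dimethyl (1-diazo-2-oxopropyl)phosphonate, CC(=O)C(=[N+]=[N-])P(=O)(OC)OC
Why: Seyferth–Gilbert homologation in the Ohira–Bestmann variant; the anion of dimethyl (diazomethyl)phosphonate formed in situ should convert the aldehyde into the terminal alkyne with loss of N2.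

Step 5
Reactants: 5 1-ethynyl-2-methoxy-5-(2-methylbut-3-en-2-yl)-4-(propan-2-yloxy)benzene
Product: 6 2-[2-methoxy-5-(2-methylbut-3-en-2-yl)-4-(propan-2-yloxy)phenyl]prop-2-enoic acid
Conditions: CO (30 bar), H2O, Pd(OAc)2 (1 mol %), 2-(diphenylphosphino)pyridine, MeSO3H (cat.), THF, 50 °C
Reagents that add atoms: carbon monoxide, [C-]#[O+]; water, O
Why: Palladium-catalysed Markovnikov hydroxycarbonylation of a terminal aryl alkyne should place CO2H on the internal carbon; the alkyne reacts far faster than the hindered vinyl group.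

Step 6
Reactants: 6 2-[2-methoxy-5-(2-methylbut-3-en-2-yl)-4-(propan-2-yloxy)phenyl]prop-2-enoic acid; 7 3,5-dimethoxyphenol
Product: 8 3,5-dimethoxyphenyl 2-[2-methoxy-5-(2-methylbut-3-en-2-yl)-4-(propan-2-yloxy)phenyl]prop-2-enoate
Conditions: DCC, DMAP (cat.), CH2Cl2, 0 °C → rt
Reagents that add atoms: none
Why: Steglich esterification joins the two halves under neutral conditions through the ester oxygen that later becomes O1.

Step 7
Reactants: 8 3,5-dimethoxyphenyl 2-[2-methoxy-5-(2-methylbut-3-en-2-yl)-4-(propan-2-yloxy)phenyl]prop-2-enoate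
Product: 10 rac-5,7-dimethoxy-3-[2-methoxy-5-(2-methylbut-3-en-2-yl)-4-(propan-2-yloxy)phenyl]-2,3-dihydro-4H-chromen-4-one, via aryl vinyl ketone 9 (not isolated)
Conditions: TiCl4 (3 equiv), 2,6-di-tert-butyl-4-methylpyridine (1.2 equiv), CH2Cl2, −20 °C → rt; then aq. NaOAc, rt
Reagents that add atoms: none
Why: TiCl4 should ionise the electron-rich aryl ester and return the acyl group to the ortho carbon of the titanium phenoxide (Lewis-acid Fries rearrangement, C4–C4a), and the oxygen freed in this way adds to the CH2 terminus of aryl 1-arylvinyl ketone 9 (oxa-Michael addition, O1–C2) once the titanium chelate is hydrolysed in the buffered quench, so ester 8 isomerises to the chromanone with no atom lost. The closest known reaction type is the Lewis-acid Fries rearrangement of aryl esters of α,β-unsaturated acids that ends in chroman-4-ones (tandem Fries/oxa-Michael). Ring C closes in the 6-endo-trig mode. C3 arises by uncontrolled protonation of the enol, so 10 is a racemate by design, since this enolisable α-aryl ketone centre is more safely set after the last Lewis-acid step (step 10). The step needs ortho over para acyl migration and acylation over conjugate C-alkylation. These are secured because the two ortho carbons of the 3,5-dimethoxyphenyl group are equivalent and activated by three oxygens, the titanium phenoxide delivers the acyl group to its own ortho carbon, only the ortho ketone is drained by ring closure, a Nazarov closure is blocked because both ortho positions of the ketone-bearing ring carry oxygen, and the hindered pyridine traps the HCl formed so that the 1,1-dimethylallyl and isopropyl ether groups do not meet protic acid.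

Step 8
Reactants: 10 rac-5,7-dimethoxy-3-[2-methoxy-5-(2-methylbut-3-en-2-yl)-4-(propan-2-yloxy)phenyl]-2,3-dihydro-4H-chromen-4-one
Product: 11 rac-5-hydroxy-3-[4-hydroxy-2-methoxy-5-(2-methylbut-3-en-2-yl)phenyl]-7-methoxy-2,3-dihydro-4H-chromen-4-one
Conditions: BCl3 (5 equiv), CH2Cl2, −78 → 0 °C; then ice-water
Reagents that add atoms: none
Why: BCl3 should cleave the methyl ether peri to the ketone through a six-membered boron chelate and the isopropyl ether through its secondary alkyl group, while the unchelated methyl ethers at C7 and C2' remain (chelation-controlled and isopropyl-selective ether cleavage).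

Step 9
Reactants: 11 rac-5-hydroxy-3-[4-hydroxy-2-methoxy-5-(2-methylbut-3-en-2-yl)phenyl]-7-methoxy-2,3-dihydro-4H-chromen-4-one
Product: 12 7-methoxy-3-{2-methoxy-5-(2-methylbut-3-en-2-yl)-4-[(trimethylsilyl)oxy]phenyl}-4,5-bis[(trimethylsilyl)oxy]-2H-chromene
Conditions: TMSOTf (3.5 equiv), Et3N (5 equiv), CH2Cl2, 0 °C; pentane, filtration under argon, used crude
Reagents that add atoms: trimethylsilyl trifluoromethanesulfonate, C[Si](C)(C)OS(=O)(=O)C(F)(F)F
Why: Soft enolisation gives the only possible silyl enol ether (C3 is the only α-carbon bearing hydrogen) and silylates both phenols, which erases the stereocentre and provides an achiral substrate for step 10.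

Step 10
Reactants: 12 7-methoxy-3-{2-methoxy-5-(2-methylbut-3-en-2-yl)-4-[(trimethylsilyl)oxy]phenyl}-4,5-bis[(trimethylsilyl)oxy]-2H-chromene
Product: 14 (3S)-5-hydroxy-3-[4-hydroxy-2-methoxy-5-(2-methylbut-3-en-2-yl)phenyl]-7-methoxy-2,3-dihydro-4H-chromen-4-one, via bis-silyl ketone 13 (not isolated)
Conditions: enantiopure 3,3'-bis(2,4,6-triisopropylphenyl)-1,1'-binaphthyl-2,2'-diyl N-(trifluoromethylsulfonyl)thiophosphoramide (5 mol %), PhOH (1.1 equiv), toluene, rt; then MeOH, citric acid (cat.), 0 °C
Reagents that add atoms: none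
Why: Chiral Brønsted acid-catalysed enantioselective protonation of a silyl enol ether of an α-aryl cyclic ketone, with phenol as stoichiometric achiral proton source; the chiral contact ion pair should deliver the proton to one face of C3 to set (3S), the acidic methanolysis then removes the two aryl silyl groups without enolisation, and the catalyst antipode that gives (3S) is to be confirmed in a first run, both antipodes being accessible.

**Compound list**

1 | 4-hydroxy-2-methoxybenzaldehyde | COc1cc(O)ccc1C=O | starting material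
2 | 2-methoxy-4-[(3-methylbut-2-en-1-yl)oxy]benzaldehyde | COc1cc(OCC=C(C)C)ccc1C=O | intermediate
3 | 4-hydroxy-2-methoxy-5-(2-methylbut-3-en-2-yl)benzaldehyde | COc1cc(O)c(C(C)(C)C=C)cc1C=O | intermediate
4 | 2-methoxy-5-(2-methylbut-3-en-2-yl)-4-(propan-2-yloxy)benzaldehyde | COc1cc(OC(C)C)c(C(C)(C)C=C)cc1C=O | intermediate
5 | 1-ethynyl-2-methoxy-5-(2-methylbut-3-en-2-yl)-4-(propan-2-yloxy)benzene | COc1cc(OC(C)C)c(C(C)(C)C=C)cc1C#C | intermediate
6 | 2-[2-methoxy-5-(2-methylbut-3-en-2-yl)-4-(propan-2-yloxy)phenyl]prop-2-enoic acid | COc1cc(OC(C)C)c(C(C)(C)C=C)cc1C(=C)C(=O)O | intermediate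
7 | 3,5-dimethoxyphenol | COc1cc(O)cc(OC)c1 | starting material
8 | 3,5-dimethoxyphenyl 2-[2-methoxy-5-(2-methylbut-3-en-2-yl)-4-(propan-2-yloxy)phenyl]prop-2-enoate | COc1cc(OC)cc(OC(=O)C(=C)c2cc(C(C)(C)C=C)c(OC(C)C)cc2OC)c1 | intermediate
9 | 1-(2-hydroxy-4,6-dimethoxyphenyl)-2-[2-methoxy-5-(2-methylbut-3-en-2-yl)-4-(propan-2-yloxy)phenyl]prop-2-en-1-one (not isolated) | COc1cc(O)c(C(=O)C(=C)c2cc(C(C)(C)C=C)c(OC(C)C)cc2OC)c(OC)c1 | intermediate
10 | rac-5,7-dimethoxy-3-[2-methoxy-5-(2-methylbut-3-en-2-yl)-4-(propan-2-yloxy)phenyl]-2,3-dihydro-4H-chromen-4-one | C=CC(C)(C)c1cc(C2COc3cc(OC)cc(OC)c3C2=O)c(OC)cc1OC(C)C | intermediate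
11 | rac-5-hydroxy-3-[4-hydroxy-2-methoxy-5-(2-methylbut-3-en-2-yl)phenyl]-7-methoxy-2,3-dihydro-4H-chromen-4-one | C=CC(C)(C)c1cc(C2COc3cc(OC)cc(O)c3C2=O)c(OC)cc1O | intermediate
12 | 7-methoxy-3-{2-methoxy-5-(2-methylbut-3-en-2-yl)-4-[(trimethylsilyl)oxy]phenyl}-4,5-bis[(trimethylsilyl)oxy]-2H-chromene | C=CC(C)(C)c1cc(C2=C(O[Si](C)(C)C)c3c(O[Si](C)(C)C)cc(OC)cc3OC2)c(OC)cc1O[Si](C)(C)C | intermediate
13 | (3S)-7-methoxy-3-{2-methoxy-5-(2-methylbut-3-en-2-yl)-4-[(trimethylsilyl)oxy]phenyl}-5-[(trimethylsilyl)oxy]-2,3-dihydro-4H-chromen-4-one (not isolated) | C=CC(C)(C)c1cc([C@H]2COc3cc(OC)cc(O[Si](C)(C)C)c3C2=O)c(OC)cc1O[Si](C)(C)C | intermediate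
14 | (3S)-5-hydroxy-3-[4-hydroxy-2-methoxy-5-(2-methylbut-3-en-2-yl)phenyl]-7-methoxy-2,3-dihydro-4H-chromen-4-one | C=CC(C)(C)c1cc([C@H]2COc3cc(OC)cc(O)c3C2=O)c(OC)cc1O | target

**Step count and risks**

Total step count: 10. Longest linear sequence: 10 steps (1 → 14); 3,5-dimethoxyphenol 7 enters at step 6.

Steps most likely to fail:

- **Step 10.** Proton delivery to the enol ether may show poor facial selectivity, or an uncatalysed background protonation by phenol may compete. The stereocentre would then be fixed by reduction under dynamic kinetic resolution, setting out from racemic ketone 10. Asymmetric transfer hydrogenation with RuCl(p-cymene)[(S,S)-TsDPEN] in HCO2H/Et3N and EtOAc at 40 °C should reduce one enantiomer while the amine racemises C3 of the remaining ketone. This should give the cis alcohol (3S,4S)-5,7-dimethoxy-3-[2-methoxy-5-(2-methylbut-3-en-2-yl)-4-(propan-2-yloxy)phenyl]-3,4-dihydro-2H-chromen-4-ol F1. Oxidation with Dess–Martin periodinane (NaHCO3, CH2Cl2, 0 °C), which is non-basic and should leave C3 untouched, would give (3S)-5,7-dimethoxy-3-[2-methoxy-5-(2-methylbut-3-en-2-yl)-4-(propan-2-yloxy)phenyl]-2,3-dihydro-4H-chromen-4-one F2. BCl3 in CH2Cl2 at −78 → 0 °C, as in step 8, would then remove the 5-O-methyl and isopropyl groups and arrive at target 14.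

- **Step 7.** The Lewis acid may divert ester 8 by conjugate C-alkylation to the isomeric dihydrocoumarin, by para acyl migration, or by acid-induced degradation of the 1,1-dimethylallyl or isopropyl ether group. The two bonds would then be made one after the other, setting out from acid 6. Boc2O, DMAP (cat.) and t-BuOH should give tert-butyl 2-[2-methoxy-5-(2-methylbut-3-en-2-yl)-4-(propan-2-yloxy)phenyl]prop-2-enoate F3. Base-catalysed oxa-Michael addition of phenol 7 (Cs2CO3 cat., MeCN, 40 °C) should give racemic tert-butyl 3-(3,5-dimethoxyphenoxy)-2-[2-methoxy-5-(2-methylbut-3-en-2-yl)-4-(propan-2-yloxy)phenyl]propanoate F4. Brief TFA/CH2Cl2 at 0 °C would free racemic 3-(3,5-dimethoxyphenoxy)-2-[2-methoxy-5-(2-methylbut-3-en-2-yl)-4-(propan-2-yloxy)phenyl]propanoic acid F5. This is cyclised in the same flask with (CF3CO)2O by intramolecular Friedel–Crafts acylation at the activated ortho carbon, rejoining the route at 10.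

- **Step 2.** The thermal rearrangement may give mixtures through migration to C3, a second sigmatropic shift, or loss of the prenyl group. The quaternary benzylic carbon would then be made by cross-coupling, setting out from 1. Bromination (Br2, AcOH, rt; ortho to OH at C5) should give 5-bromo-4-hydroxy-2-methoxybenzaldehyde F6. O-Isopropylation as in step 3 gives 5-bromo-2-methoxy-4-(propan-2-yloxy)benzaldehyde F7. Palladium-catalysed γ-selective (branched) Suzuki–Miyaura coupling with 4,4,5,5-tetramethyl-2-(3-methylbut-2-en-1-yl)-1,3,2-dioxaborolane (Pd(OAc)2, bulky dialkylbiarylphosphine, K3PO4, THF/H2O, 40 °C) should then give aldehyde 4, where the route is rejoined.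

Further compounds
F1 | step 10 | (3S,4S)-5,7-dimethoxy-3-[2-methoxy-5-(2-methylbut-3-en-2-yl)-4-(propan-2-yloxy)phenyl]-3,4-dihydro-2H-chromen-4-ol | C=CC(C)(C)c1cc([C@H]2COc3cc(OC)cc(OC)c3[C@H]2O)c(OC)cc1OC(C)C
F2 | step 10 | (3S)-5,7-dimethoxy-3-[2-methoxy-5-(2-methylbut-3-en-2-yl)-4-(propan-2-yloxy)phenyl]-2,3-dihydro-4H-chromen-4-one | C=CC(C)(C)c1cc([C@H]2COc3cc(OC)cc(OC)c3C2=O)c(OC)cc1OC(C)C
F3 | step 7 | tert-butyl 2-[2-methoxy-5-(2-methylbut-3-en-2-yl)-4-(propan-2-yloxy)phenyl]prop-2-enoate | COc1cc(OC(C)C)c(C(C)(C)C=C)cc1C(=C)C(=O)OC(C)(C)C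
F4 | step 7 | rac-tert-butyl 3-(3,5-dimethoxyphenoxy)-2-[2-methoxy-5-(2-methylbut-3-en-2-yl)-4-(propan-2-yloxy)phenyl]propanoate | COc1cc(OC)cc(OCC(C(=O)OC(C)(C)C)c2cc(C(C)(C)C=C)c(OC(C)C)cc2OC)c1
F5 | step 7 | rac-3-(3,5-dimethoxyphenoxy)-2-[2-methoxy-5-(2-methylbut-3-en-2-yl)-4-(propan-2-yloxy)phenyl]propanoic acid | COc1cc(OC)cc(OCC(C(=O)O)c2cc(C(C)(C)C=C)c(OC(C)C)cc2OC)c1
F6 | step 2 | 5-bromo-4-hydroxy-2-methoxybenzaldehyde | COc1cc(O)c(Br)cc1C=O
F7 | step 2 | 5-bromo-2-methoxy-4-(propan-2-yloxy)benzaldehyde | COc1cc(OC(C)C)c(Br)cc1C=O
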